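**Strategy**

The cyclohexene ring B (C5–C10; drimane-type locants, C10 = methyl-bearing ring-fusion carbon) is disconnected across C5–C10 and C6–C7. A catalytic enantioselective intramolecular Diels–Alder reaction joins a 2-silyloxy diene (C7=C8(OSi)–C9=C10) to a tethered vinyl ketone (C6=C5–C4=O), closing rings A and B at once and setting the quaternary C10. Its precursor is a linear, achiral (E)-decatrienone made from 5-hexyn-1-ol. The adduct holds two differentiated carbonyl equivalents: the C4 ketone delivers the axial C3 methyl and the exocyclic methylene, the C8 silyl enol ether the α-benzyl group at C9 and then, via an enol triflate, the C7=C8 methyl alkene. Side-chain acid and hydroquinone are unveiled last.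

Key step: step 7

Remark on locants: ring A = C1, C2, C3, C4, C5, C10 (C3 methyl, C4 methylidene); ring B = C5, C6, C7, C8, C9, C10 (C7=C8, C8 methyl, C9 bearing the benzylic C11); β is the face of the C10 methyl, α the opposite face.

Remark on the target: it is (1R,4aS,6R,8aR) in naphthalene locants, that is trans-fused (5α-H, 10β-methyl) with the C3 methyl α (axial) and the C9 benzyl group α (trans to the C10 methyl).

Assumption on step 7: the (R)-configured catalyst is specified from the α-C–H···O coordination model for vinyl ketones, which predicts addition of the diene to the C5 Re face; the sense of induction is to be confirmed on adduct 13.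

Assumption on materials: 5-hexyn-1-ol, 2-bromo-1,4-dimethoxybenzene and all reagents named are taken as commercially available.

**Route**

Step 1
Reactants: 1 5-hexyn-1-ol
Product: 3 (E)-6-iodo-5-methylhex-5-en-1-ol, via alkenylalane 2 (not isolated)
Conditions: Me3Al (3 equiv), Cp2ZrCl2 (0.25 equiv), CH2Cl2, 0 °C to rt; then I2, THF, −30 to 0 °C; aqueous potassium sodium tartrate
Reagents that add atoms: trimethylaluminium, C[Al](C)C; iodine, II
Why: Zirconium-catalysed syn-carboalumination of the terminal alkyne (Negishi carboalumination) places the methyl group on the internal carbon and aluminium on the terminus, and iodinolysis with retention should give the (E)-iodide only.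

Step 2
Reactants: 3 (E)-6-iodo-5-methylhex-5-en-1-ol
Product: 5 (E)-6-iodo-5-methylhex-5-enoic acid, via iodo aldehyde 4 (not isolated)
Conditions: TEMPO (0.2 equiv), PhI(OAc)2 (2.2 equiv), MeCN/H2O 1:1, rt
Reagents that add atoms: water, O
Why: Oxoammonium-mediated oxidation of the primary alcohol runs through the aldehyde and its hydrate to the acid in aqueous acetonitrile and should leave the alkenyl iodide untouched.

Step 3
Reactants: 5 (E)-6-iodo-5-methylhex-5-enoic acid
Product: 7 (E)-6-iodo-N-methoxy-N,5-dimethylhex-5-enamide, via acyl imidazole 6 (not isolated)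
Conditions: 1,1′-carbonyldiimidazole, CH2Cl2, rt; then MeNH(OMe)·HCl, rt
Reagents that add atoms: N,O-dimethylhydroxylamine hydrochloride, CNOC.Cl
Why: Activation of the acid as the acyl imidazole and aminolysis is a standard Weinreb amide formation.

Step 4
Reactants: 7 (E)-6-iodo-N-methoxy-N,5-dimethylhex-5-enamide
Product: 9 (E)-N-methoxy-N,5-dimethyl-7-oxooct-5-enamide, via ethoxy diene 8 (not isolated)
Conditions: tributyl(1-ethoxyvinyl)stannane, Pd(PPh3)4 (5 mol %), CuI (10 mol %), DMF, 50 °C; then 1 M HCl, THF, 0 °C
Reagents that add atoms: tributyl(1-ethoxyvinyl)stannane, C=C(OCC)[Sn](CCCC)(CCCC)CCCC; water, O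
Why: Stille coupling proceeds with retention of the alkene geometry, and mild acid hydrolysis of the enol ether unveils the methyl ketone as the (E)-enone without a free hydroxyl group that could add to it.

Step 5
Reactants: 9 (E)-N-methoxy-N,5-dimethyl-7-oxooct-5-enamide
Product: 10 (E)-N-methoxy-N,5-dimethyl-7-[(triisopropylsilyl)oxy]octa-5,7-dienamide
Conditions: iPr3SiOTf, Et3N, CH2Cl2, −78 to 0 °C
Reagents that add atoms: triisopropylsilyl trifluoromethanesulfonate, CC(C)[Si](C(C)C)(C(C)C)OS(=O)(=O)C(F)(F)F
Why: Soft enolisation of the methyl ketone at its α′-methyl group should give the cross-conjugated 2-silyloxy diene, while the much less acidic Weinreb amide is not enolised.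

Step 6
Reactants: 10 (E)-N-methoxy-N,5-dimethyl-7-[(triisopropylsilyl)oxy]octa-5,7-dienamide
Product: 12 (E)-7-methyl-9-[(triisopropylsilyl)oxy]deca-1,7,9-trien-3-one, via magnesium hemiaminal 11 (not isolated)
Conditions: CH2=CHMgBr (1.5 equiv), THF, −78 to −20 °C; inverse quench into cold pH 7 buffer; kept cold and dilute, used at once
Reagents that add atoms: vinylmagnesium bromide, C=C[Mg]Br
Why: In this Weinreb ketone synthesis the chelated tetrahedral adduct prevents over-addition and collapses only on quench to the vinyl ketone, and the silyl enol ether is inert to the Grignard reagent.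

Step 7
Reactants: 12 (E)-7-methyl-9-[(triisopropylsilyl)oxy]deca-1,7,9-trien-3-one
Product: 13 (4aR,8aS)-4a-methyl-6-[(triisopropylsilyl)oxy]-3,4,4a,7,8,8a-hexahydronaphthalen-1(2H)-one (cis-fused, C5-H and C10-methyl both β)
Conditions: (R)-3,3-diphenyl-1-(o-tolyl)tetrahydro-1H,3H-pyrrolo[1,2-c][1,3,2]oxazaborole (20 mol %), Tf2NH (17 mol %), CH2Cl2, −78 to −40 °C
Reagents that add atoms: none
Why: The protonated oxazaborolidine binds the carbonyl of the s-trans vinyl ketone (α-C–H···O contact) and lowers its LUMO, so the electron-rich 2-silyloxy diene (largest HOMO coefficient at C7) should add in a concerted but strongly asynchronous [4+2] in which C6–C7 is advanced and C5–C10 follows, which is what should let the quaternary C10 form despite the inside methyl group of the (E)-diene. The closest known reaction type is the oxazaborolidinium-catalysed enantioselective Diels–Alder reaction of 2-silyloxy dienes with enones, used here in its intramolecular form (type 1 intramolecular Diels–Alder reaction of a 1,7,9-decatrien-3-one). Ring B (C5–C10) is closed by the suprafacial cycloaddition itself, and ring A (C1–C5, C10) is closed through the three-carbon tether by the same C5–C10 bond, which gives the fused decalin. The relative configuration at C5 and C10 (cis) follows from the endo transition state with the tether carbonyl under the diene, which Lewis acid activation favours for decatrienones with the ketone in the tether, and the absolute configuration follows from the catalyst, whose aryl group should shield the C5 Si face so that the diene adds to the C5 Re face. The step needs endo/exo and π-facial selectivity (the regiochemistry is fixed by the tether); any exo (trans-fused) adduct belongs to the opposite C10 series and is removed by chromatography before step 8. The silyl enol ether (C8=C9) that remains in ring B is the regiodefined enolate equivalent needed in step 12.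

Step 8
Reactants: 13 cis-fused adduct
Product: 14 (4aR,8aR)-4a-methyl-6-[(triisopropylsilyl)oxy]-3,4,4a,7,8,8a-hexahydronaphthalen-1(2H)-one (trans-fused, 5α-H, 10β-methyl)
Conditions: DBU (0.3 equiv), toluene, 60 °C
Reagents that add atoms: none
Why: Base-mediated epimerisation at C5 through the enolate should lead under thermodynamic control to the trans-fused decalone, which is expected to be the more stable isomer, while C10 cannot change.

Step 9
Reactants: 14 trans-fused ketone
Product: 16 (2R,4aR,8aR)-2,4a-dimethyl-6-[(triisopropylsilyl)oxy]-3,4,4a,7,8,8a-hexahydronaphthalen-1(2H)-one (3α-methyl, axial), via lithium enolate 15 (not isolated)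
Conditions: LiN(iPr)2 (1.05 equiv), THF, −78 °C; MeI (3 equiv), −78 to −40 °C; cold aqueous NH4Cl
Reagents that add atoms: iodomethane, CI
Why: Kinetic deprotonation occurs at the less substituted C3, and SN2 methylation of the enolate should take place on the α face, which is both the axial trajectory (chair-like transition state) and the face opposite the C10 methyl group, so that the new C3 centre carries the axial methyl group.

Step 10
Reactants: 16 3α-methyl ketone
Product: 17 triisopropyl{[(4aS,6R,8aS)-6,8a-dimethyl-5-methylidene-3,4,4a,5,6,7,8,8a-octahydronaphthalen-2-yl]oxy}silane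
Conditions: Cp2Ti(μ-CH2)(μ-Cl)AlMe2 (Tebbe reagent, 1.5 equiv), pyridine, THF/toluene, −40 to 0 °C
Reagents that add atoms: Tebbe reagent, C[Al](C)C[Ti](Cl)(C1C=CC=C1)C1C=CC=C1
Why: Tebbe methylenation through an oxatitanacyclobutane converts hindered, enolisable ketones to methylidene groups under non-basic conditions, so the axial C3 methyl group should not epimerise and the silyl enol ether is untouched.

Step 11
Reactants: 18 2-bromo-1,4-dimethoxybenzene
Product: 20 1-bromo-4-(bromomethyl)-2,5-dimethoxybenzene, via benzylic alcohol 19 (not isolated)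
Conditions: (CH2O)n, HBr (33 % in AcOH), 50 °C
Reagents that add atoms: formaldehyde (as paraformaldehyde), C=O; hydrogen bromide, Br
Why: Bromomethylation (Blanc-type electrophilic aromatic substitution) should occur at the position para to bromine and ortho to a methoxy group, the most activated and least hindered site.

Step 12
Reactants: 17 silyl enol ether; 20 1-bromo-4-(bromomethyl)-2,5-dimethoxybenzene
Product: 22 (1S,4aS,6R,8aS)-1-[(4-bromo-2,5-dimethoxyphenyl)methyl]-6,8a-dimethyl-5-methylidene-3,4,4a,5,6,7,8,8a-octahydronaphthalen-2(1H)-one (9α-benzyl), via ammonium enolate 21 (not isolated)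
Conditions: Bu4NF (anhydrous, dried over 4 Å sieves, 1.1 equiv), 20 (1.3 equiv) present from the start, THF, −78 to 0 °C
Reagents that add atoms: none
Why: Fluoride cleavage of the silyl enol ether gives the regiodefined C8–C9 enolate, whose SN2 benzylation at C9 should occur axially on the α face, anti to the neighbouring C10 methyl group, and so sets C9 trans to that methyl group.

Step 13
Reactants: 22 9α-benzyl ketone
Product: 24 (1S,4aS,6R,8aS)-1-[(4-bromo-2,5-dimethoxyphenyl)methyl]-6,8a-dimethyl-5-methylidene-1,4,4a,5,6,7,8,8a-octahydronaphthalen-2-yl trifluoromethanesulfonate, via potassium enolate 23 (not isolated)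
Conditions: KN(SiMe3)2 (1.1 equiv), THF, −78 °C; PhNTf2, −78 to 0 °C
Reagents that add atoms: N-phenylbis(trifluoromethanesulfonimide), O=S(=O)(N(c1ccccc1)S(=O)(=O)C(F)(F)F)C(F)(F)F
Why: Kinetic enolisation takes the accessible C7 methylene and not the hindered tertiary C9–H, and O-triflation of this enolate fixes the double bond at C7=C8 without touching the C9 centre.

Step 14
Reactants: 24 enol triflate
Product: 25 1-bromo-4-{[(1R,4aS,6R,8aR)-2,6,8a-trimethyl-5-methylidene-1,4,4a,5,6,7,8,8a-octahydronaphthalen-1-yl]methyl}-2,5-dimethoxybenzene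
Conditions: MeMgBr (1.5 equiv), Fe(acac)3 (5 mol %), THF/NMP, −30 to 0 °C
Reagents that add atoms: methylmagnesium bromide, C[Mg]Br
Why: Iron-catalysed Kumada-type cross-coupling of alkenyl triflates with Grignard reagents is fast at low temperature, and the electron-rich aryl bromide should not react under these conditions.

Step 15
Reactants: 25 aryl bromide
Product: 26 ethyl 2-(2,5-dimethoxy-4-{[(1R,4aS,6R,8aR)-2,6,8a-trimethyl-5-methylidene-1,4,4a,5,6,7,8,8a-octahydronaphthalen-1-yl]methyl}phenyl)acetate
Conditions: BrZnCH2CO2Et (0.5 M in THF, 2 equiv), Pd2(dba)3 (2.5 mol %), XPhos (10 mol %), THF, 60 °C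
Reagents that add atoms: (2-ethoxy-2-oxoethyl)zinc bromide, CCOC(=O)C[Zn]Br
Why: Negishi-type coupling of a Reformatsky reagent with an aryl bromide (oxidative addition to zerovalent palladium, transmetalation, reductive elimination) installs the acetate side chain under neutral conditions that the alkenes tolerate.

Step 16
Reactants: 26 ethyl ester
Product: 28 2-(2,5-dimethoxy-4-{[(1R,4aS,6R,8aR)-2,6,8a-trimethyl-5-methylidene-1,4,4a,5,6,7,8,8a-octahydronaphthalen-1-yl]methyl}phenyl)acetic acid, via lithium carboxylate 27 (not isolated)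
Conditions: LiOH, THF/H2O, rt; then 1 M HCl to pH 3
Reagents that add atoms: lithium hydroxide, [Li+].[OH-]
Why: Saponification of the unhindered ethyl ester should proceed without affecting any stereocentre, since none is enolisable at this stage.

Step 17
Reactants: 28 dimethoxyaryl acetic acid
Product: 30 2-(2,5-dihydroxy-4-{[(1R,4aS,6R,8aR)-2,6,8a-trimethyl-5-methylidene-1,4,4a,5,6,7,8,8a-octahydronaphthalen-1-yl]methyl}phenyl)acetic acid (target), via quinone 29 (not isolated)
Conditions: (NH4)2Ce(NO3)6 (2.5 equiv), MeCN/H2O, 0 °C, 10 min; extraction into EtOAc; aqueous Na2S2O4, rt, under argon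
Reagents that add atoms: water, O
Why: Oxidative demethylation of the 1,4-dimethoxyarene by tetravalent cerium should give the p-quinone, which dithionite reduces at once to the hydroquinone, and the short, cold oxidation should spare the two alkenes and the acid.

**Compound list**

1 | 5-hexyn-1-ol | C#CCCCCO | starting material
2 | {[(E)-6-(dimethylalumanyl)-5-methylhex-5-en-1-yl]oxy}dimethylalane (alkenylalane) | C[Al](C)OCCCC/C(C)=C/[Al](C)C | intermediate
3 | (E)-6-iodo-5-methylhex-5-en-1-ol | OCCCC/C(C)=C/I | intermediate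
4 | (E)-6-iodo-5-methylhex-5-enal | O=CCCC/C(C)=C/I | intermediate
5 | (E)-6-iodo-5-methylhex-5-enoic acid | OC(=O)CCC/C(C)=C/I | intermediate
6 | (E)-1-(1H-imidazol-1-yl)-6-iodo-5-methylhex-5-en-1-one (acyl imidazole) | O=C(CCC/C(C)=C/I)n1ccnc1 | intermediate
7 | (E)-6-iodo-N-methoxy-N,5-dimethylhex-5-enamide | CON(C)C(=O)CCC/C(C)=C/I | intermediate
8 | (E)-7-ethoxy-N-methoxy-N,5-dimethylocta-5,7-dienamide | CON(C)C(=O)CCC/C(C)=C/C(=C)OCC | intermediate
9 | (E)-N-methoxy-N,5-dimethyl-7-oxooct-5-enamide | CON(C)C(=O)CCC/C(C)=C/C(C)=O | intermediate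
10 | (E)-N-methoxy-N,5-dimethyl-7-[(triisopropylsilyl)oxy]octa-5,7-dienamide | CON(C)C(=O)CCC/C(C)=C/C(=C)O[Si](C(C)C)(C(C)C)C(C)C | intermediate
11 | bromomagnesium alkoxide of the vinyl adduct of 10 (tetrahedral N-methoxy-N-methyl hemiaminal) | C=CC(O[Mg]Br)(N(C)OC)CCC/C(C)=C/C(=C)O[Si](C(C)C)(C(C)C)C(C)C | intermediate
12 | (E)-7-methyl-9-[(triisopropylsilyl)oxy]deca-1,7,9-trien-3-one | C=CC(=O)CCC/C(C)=C/C(=C)O[Si](C(C)C)(C(C)C)C(C)C | intermediate
13 | (4aR,8aS)-4a-methyl-6-[(triisopropylsilyl)oxy]-3,4,4a,7,8,8a-hexahydronaphthalen-1(2H)-one (cis-fused) | O=C1CCC[C@]2(C)C=C(O[Si](C(C)C)(C(C)C)C(C)C)CC[C@H]12 | intermediate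
14 | (4aR,8aR)-4a-methyl-6-[(triisopropylsilyl)oxy]-3,4,4a,7,8,8a-hexahydronaphthalen-1(2H)-one (trans-fused) | O=C1CCC[C@]2(C)C=C(O[Si](C(C)C)(C(C)C)C(C)C)CC[C@@H]12 | intermediate
15 | lithium enolate of 14 (C3=C4) | [Li]OC1=CCC[C@]2(C)C=C(O[Si](C(C)C)(C(C)C)C(C)C)CC[C@@H]12 | intermediate
16 | (2R,4aR,8aR)-2,4a-dimethyl-6-[(triisopropylsilyl)oxy]-3,4,4a,7,8,8a-hexahydronaphthalen-1(2H)-one (3α-methyl, axial) | O=C1[C@H](C)CC[C@]2(C)C=C(O[Si](C(C)C)(C(C)C)C(C)C)CC[C@@H]12 | intermediate
17 | triisopropyl{[(4aS,6R,8aS)-6,8a-dimethyl-5-methylidene-3,4,4a,5,6,7,8,8a-octahydronaphthalen-2-yl]oxy}silane | C=C1[C@H](C)CC[C@]2(C)C=C(O[Si](C(C)C)(C(C)C)C(C)C)CC[C@@H]12 | intermediate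
18 | 2-bromo-1,4-dimethoxybenzene | COc1ccc(OC)c(Br)c1 | starting material
19 | (4-bromo-2,5-dimethoxyphenyl)methanol | OCc1cc(OC)c(Br)cc1OC | intermediate
20 | 1-bromo-4-(bromomethyl)-2,5-dimethoxybenzene | BrCc1cc(OC)c(Br)cc1OC | intermediate
21 | tetrabutylammonium enolate (C8–O, C8=C9) from 17 | C=C1[C@H](C)CC[C@]2(C)C=C([O-])CC[C@@H]12.CCCC[N+](CCCC)(CCCC)CCCC | intermediate
22 | (1S,4aS,6R,8aS)-1-[(4-bromo-2,5-dimethoxyphenyl)methyl]-6,8a-dimethyl-5-methylidene-3,4,4a,5,6,7,8,8a-octahydronaphthalen-2(1H)-one | C=C1[C@H](C)CC[C@]2(C)[C@H](Cc3cc(OC)c(Br)cc3OC)C(=O)CC[C@@H]12 | intermediate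
23 | potassium enolate of 22 (C7=C8) | C=C1[C@H](C)CC[C@]2(C)[C@H](Cc3cc(OC)c(Br)cc3OC)C(O[K])=CC[C@@H]12 | intermediate
24 | (1S,4aS,6R,8aS)-1-[(4-bromo-2,5-dimethoxyphenyl)methyl]-6,8a-dimethyl-5-methylidene-1,4,4a,5,6,7,8,8a-octahydronaphthalen-2-yl trifluoromethanesulfonate | C=C1[C@H](C)CC[C@]2(C)[C@H](Cc3cc(OC)c(Br)cc3OC)C(OS(=O)(=O)C(F)(F)F)=CC[C@@H]12 | intermediate
25 | 1-bromo-4-{[(1R,4aS,6R,8aR)-2,6,8a-trimethyl-5-methylidene-1,4,4a,5,6,7,8,8a-octahydronaphthalen-1-yl]methyl}-2,5-dimethoxybenzene | C=C1[C@H](C)CC[C@]2(C)[C@H](Cc3cc(OC)c(Br)cc3OC)C(C)=CC[C@@H]12 | intermediate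
26 | ethyl 2-(2,5-dimethoxy-4-{[(1R,4aS,6R,8aR)-2,6,8a-trimethyl-5-methylidene-1,4,4a,5,6,7,8,8a-octahydronaphthalen-1-yl]methyl}phenyl)acetate | C=C1[C@H](C)CC[C@]2(C)[C@H](Cc3cc(OC)c(CC(=O)OCC)cc3OC)C(C)=CC[C@@H]12 | intermediate
27 | lithium carboxylate of 28 | C=C1[C@H](C)CC[C@]2(C)[C@H](Cc3cc(OC)c(CC(=O)O[Li])cc3OC)C(C)=CC[C@@H]12 | intermediate
28 | 2-(2,5-dimethoxy-4-{[(1R,4aS,6R,8aR)-2,6,8a-trimethyl-5-methylidene-1,4,4a,5,6,7,8,8a-octahydronaphthalen-1-yl]methyl}phenyl)acetic acid | C=C1[C@H](C)CC[C@]2(C)[C@H](Cc3cc(OC)c(CC(=O)O)cc3OC)C(C)=CC[C@@H]12 | intermediate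
29 | 2-(3,6-dioxo-4-{[(1R,4aS,6R,8aR)-2,6,8a-trimethyl-5-methylidene-1,4,4a,5,6,7,8,8a-octahydronaphthalen-1-yl]methyl}cyclohexa-1,4-dien-1-yl)acetic acid (quinone) | C=C1[C@H](C)CC[C@]2(C)[C@H](CC3=CC(=O)C(CC(=O)O)=CC3=O)C(C)=CC[C@@H]12 | intermediate
30 | 2-(2,5-dihydroxy-4-{[(1R,4aS,6R,8aR)-2,6,8a-trimethyl-5-methylidene-1,4,4a,5,6,7,8,8a-octahydronaphthalen-1-yl]methyl}phenyl)acetic acid | C=C1[C@H](C)CC[C@]2(C)[C@H](Cc3cc(O)c(CC(=O)O)cc3O)C(C)=CC[C@@H]12 | target

**Step count and risks**

Total step count: 17. Longest linear sequence: 16 steps (steps 1 to 10 and 12 to 17); step 11 prepares the aryl fragment.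

Most likely to fail, step 7: the cycloaddition forms a quaternary centre from a diene with an inside methyl group and may be slow, so incomplete facial discrimination by the catalyst, competing uncatalysed cyclisation or endo/exo leakage could lower the enantiomeric purity. The fallback sets out from 12 and gives up asymmetric catalysis for resolution. The cyclisation is run with Me2AlCl (CH2Cl2, −78 to −20 °C) to give the racemic cis-fused adduct F1. DBU epimerisation as in step 8 then gives the racemic trans-fused ketone F2. Its enantiomers are separated by preparative chromatography on a chiral stationary phase (amylose tris(3,5-dimethylphenylcarbamate), supercritical CO2/iPrOH). The (4aR,8aR) enantiomer is 14, where the route is rejoined.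

Second, step 9: face selectivity of the enolate methylation may be insufficient, proton exchange may lead to double methylation, and the axial methyl group may epimerise to the equatorial position during work-up. The fallback sets out from 14 and uses an aza-enolate in place of the enolate. Condensation with Me2NNH2 (cat. AcOH, EtOH, 60 °C) gives the N,N-dimethylhydrazone F3. Deprotonation with LiN(iPr)2 and methylation with MeI at −78 °C should give the axially methylated hydrazone F4, because A(1,3) strain with the syn dimethylamino group enforces axial attack and keeps the new methyl group axial. Cleavage with CuCl2 in THF/pH 7 buffer, conditions that do not epimerise the α-centre, returns the route at 16.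

Third, step 12: the naked enolate may be quenched by proton transfer from adventitious water or from the product, may be benzylated on oxygen, or may react too slowly at the hindered C9 so that the axial product epimerises. The fallback sets out from 17 and 20 and activates the electrophile instead of the nucleophile. ZnBr2 (or AgOTf) in CH2Cl2 at −40 to 0 °C ionises the electron-rich benzylic bromide, and the intact silyl enol ether is alkylated at C9 from the α face in an SN1-type α-alkylation. Loss of the silyl group gives 22 directly, where the route is rejoined, so this fallback makes no new compound (F0).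

Further compounds
F1 | step 7 | racemic cis-fused adduct (13 and its enantiomer) | O=C1CCC[C@]2(C)C=C(O[Si](C(C)C)(C(C)C)C(C)C)CC[C@H]12.O=C1CCC[C@@]2(C)C=C(O[Si](C(C)C)(C(C)C)C(C)C)CC[C@@H]12
F2 | step 7 | racemic trans-fused ketone (14 and its enantiomer) | O=C1CCC[C@]2(C)C=C(O[Si](C(C)C)(C(C)C)C(C)C)CC[C@@H]12.O=C1CCC[C@@]2(C)C=C(O[Si](C(C)C)(C(C)C)C(C)C)CC[C@H]12
F3 | step 9 | N,N-dimethylhydrazone of 14 (dimethylamino group syn to C3) | CN(C)/N=C1\CCC[C@]2(C)C=C(O[Si](C(C)C)(C(C)C)C(C)C)CC[C@@H]12
F4 | step 9 | N,N-dimethylhydrazone of 16 (3α-methyl, axial) | CN(C)/N=C1\[C@H](C)CC[C@]2(C)C=C(O[Si](C(C)C)(C(C)C)C(C)C)CC[C@@H]12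
F0 | step 12 | none | none
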